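## Retrosynthetic overview

1. Germacranolide locants are used: carbocycle C1–C10, lactone O on C6, fusion carbon C7, lactone α-carbon C11, carbonyl C12, methylene C13, ester carbon C14 on C10. The two side-chain esters are removed first, giving core alcohol 16, epoxy acid 19 (Sharpless epoxidation) and hydroxy acid 25 (Evans aldol).
2. Key disconnection C7–C11: the γ-lactone of 16 is closed last, from the ten-membered epoxy phosphonoacetate 14. The enabling feature is that C7, the atom shared by lactone and carbocycle, lies between the oxygen-bearing C6 and C8, and C11 is two atoms from O6. A 7,8-trans-epoxide therefore lets the C11 carbanion of a C6-O-phosphonoacetate open the oxirane at C7 (5-exo). This sets C7, frees only the 8-OH and, after Horner–Wadsworth–Emmons reaction with CH2O in the same flask, gives the C11=C13 methylene.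
3. Ten-membered ring: ring-closing metathesis at C4=C5 of acyclic epoxy ester 13, run while the trans-oxirane (a temporary ring) still joins C6 to C9, so that six-membered closure onto the enoate is geometrically impossible.
4. Acyclic stereocontrol: C9 by catalytic enantioselective alkynylation (2 + 3); C6, C7 and C8 in one Sharpless epoxidation of dienol 10; the C1=C10 enoate by syn-hydrostannation, iodination and carbonylation of the alkyne.
5. Order of ring formation: oxirane, then carbocycle, then γ-lactone.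

Key step: step 11

Remark on the structure: the oxirane ester carries cis methyl groups (it is the epoxide of (E)-2-methylbut-2-enoic acid), and both ring alkenes are ring-cis (4Z; 1(10)E by the sequence rule).
Assumption: the antipode of the ProPhenol ligand in step 2 is chosen to deliver the 4R alcohol 4; if the first antipode tried gives 4S, the other is used.

## Route

Step 1
Reactants: 1 4-bromo-2-methylbut-1-ene
Product: 2 2-methylhex-1-en-5-yne
Conditions: LiC≡CH·H2NCH2CH2NH2, DMSO, 0 °C → rt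
Reagents that add atoms: lithium acetylide–ethylenediamine complex, [Li]C#C.NCCN
Why: SN2 alkylation of lithium acetylide by a primary homoallylic bromide in a dipolar aprotic solvent; no stereocentre is formed.

Step 2
Reactants: 2 2-methylhex-1-en-5-yne; 3 (2E)-4,4-dimethoxybut-2-enal
Product: 4 (2E,4R)-1,1-dimethoxy-9-methyldeca-2,9-dien-5-yn-4-ol
Conditions: ProPhenol ligand (20 mol%), Me2Zn (3 equiv), Ph3P=O (40 mol%), toluene, 4 °C; aq. NH4Cl
Reagents that add atoms: none
Why: Zinc/ProPhenol-catalysed enantioselective alkynylation of an α,β-unsaturated aldehyde, in which the dinuclear zinc catalyst binds the aldehyde and the zinc acetylide and sets the C9 carbinol (4R) by catalyst control while the acetal is inert.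

Step 3
Reactants: 4 (2E,4R)-1,1-dimethoxy-9-methyldeca-2,9-dien-5-yn-4-ol
Product: 5 (2E,4R)-1,1-dimethoxy-4-[(4-methoxybenzyl)oxy]-9-methyldeca-2,9-dien-5-yne
Conditions: NaH, 4-MeOC6H4CH2Cl, Bu4NI (cat.), DMF, 0 °C → rt
Reagents that add atoms: 4-methoxybenzyl chloride, COc1ccc(CCl)cc1
Why: Williamson etherification of the alkoxide, which leaves the acetal, the alkyne and the stereocentre untouched and gives an ether that cannot migrate or be ionised later.

Step 4
Reactants: 5 (2E,4R)-1,1-dimethoxy-4-[(4-methoxybenzyl)oxy]-9-methyldeca-2,9-dien-5-yne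
Product: 7 (2E,4R,5E)-5-iodo-1,1-dimethoxy-4-[(4-methoxybenzyl)oxy]-9-methyldeca-2,5,9-triene, via alkenylstannane 6 (not isolated)
Conditions: Mo(CO)3(CNtBu)3 (cat.), Bu3SnH, hydroquinone (cat.), THF, 55 °C; evaporate; then I2, CH2Cl2, 0 °C
Reagents that add atoms: iodine, II
Why: Molybdenum-catalysed syn-hydrostannation of a propargylic ether places tin on the alkyne carbon next to the oxygen-bearing carbon and hydrogen on the distal carbon from the same face, and iododestannylation with retention then gives the alkenyl iodide in which the C2 chain is cis to C9.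

Step 5
Reactants: 7 (2E,4R,5E)-5-iodo-1,1-dimethoxy-4-[(4-methoxybenzyl)oxy]-9-methyldeca-2,5,9-triene
Product: 8 methyl (2E)-2-{(1R,2E)-4,4-dimethoxy-1-[(4-methoxybenzyl)oxy]but-2-en-1-yl}-6-methylhepta-2,6-dienoate
Conditions: PdCl2(PPh3)2 (5 mol%), CO (1 atm), MeOH, Et3N, DMF, 50 °C
Reagents that add atoms: carbon monoxide, [C-]#[O+]; methanol, CO
Why: Palladium-catalysed methoxycarbonylation of an alkenyl iodide (oxidative addition, CO insertion, methanolysis) proceeds with retention of alkene geometry and so gives the (E)-enoate with C2 trans to the ester.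

Step 6
Reactants: 8 methyl (2E)-2-{(1R,2E)-4,4-dimethoxy-1-[(4-methoxybenzyl)oxy]but-2-en-1-yl}-6-methylhepta-2,6-dienoate
Product: 9 methyl (2E)-2-{(1R,2E)-1-[(4-methoxybenzyl)oxy]-4-oxobut-2-en-1-yl}-6-methylhepta-2,6-dienoate
Conditions: PPTS (cat.), acetone/H2O (9:1), 40 °C
Reagents that add atoms: water, O
Why: Mild acid hydrolysis of the dimethyl acetal releases the (E)-enal, while the 4-methoxybenzyl ether and the methyl ester are stable to pyridinium tosylate.

Step 7
Reactants: 9 methyl (2E)-2-{(1R,2E)-1-[(4-methoxybenzyl)oxy]-4-oxobut-2-en-1-yl}-6-methylhepta-2,6-dienoate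
Product: 10 methyl (2E)-2-{(1R,2E)-4-hydroxy-1-[(4-methoxybenzyl)oxy]hexa-2,5-dien-1-yl}-6-methylhepta-2,6-dienoate (both epimers at the new carbinol)
Conditions: CH2=CHMgBr (1.2 equiv), THF, −78 °C; aq. NH4Cl
Reagents that add atoms: vinylmagnesium bromide, C=C[Mg]Br
Why: 1,2-Addition of the Grignard reagent to the enal at low temperature outpaces attack on the hindered trisubstituted enoate; the C6 carbinol is formed without control and is selected in step 8.

Step 8
Reactants: 10 methyl (2E)-2-{(1R,2E)-4-hydroxy-1-[(4-methoxybenzyl)oxy]hexa-2,5-dien-1-yl}-6-methylhepta-2,6-dienoate (both epimers at the new carbinol)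
Product: 11 methyl (2E)-2-{(S)-{(2R,3R)-3-[(1R)-1-hydroxyprop-2-en-1-yl]oxiran-2-yl}[(4-methoxybenzyl)oxy]methyl}-6-methylhepta-2,6-dienoate
Conditions: Ti(OiPr)4 (0.2 equiv), D-(−)-diisopropyl tartrate (0.25 equiv), t-BuOOH (0.6 equiv), 4 Å molecular sieves, CH2Cl2, −20 °C, to about half conversion; chromatography
Reagents that add atoms: tert-butyl hydroperoxide, CC(C)(C)OO
Why: Sharpless asymmetric epoxidation under kinetic-resolution conditions should epoxidise only the 6R epimer quickly, at the E-disubstituted allylic alkene and erythro to the carbinol, giving the 7R,8R oxirane by reagent control, whereas the 6S epimer, the terminal vinyl group and the electron-poor enoate react far more slowly.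

Step 9
Reactants: 11 methyl (2E)-2-{(S)-{(2R,3R)-3-[(1R)-1-hydroxyprop-2-en-1-yl]oxiran-2-yl}[(4-methoxybenzyl)oxy]methyl}-6-methylhepta-2,6-dienoate; 12 (diethoxyphosphoryl)acetic acid
Product: 13 methyl (2E)-2-{(S)-{(2R,3R)-3-[(1R)-1-{[(diethoxyphosphoryl)acetyl]oxy}prop-2-en-1-yl]oxiran-2-yl}[(4-methoxybenzyl)oxy]methyl}-6-methylhepta-2,6-dienoate
Conditions: DCC, DMAP (cat.), CH2Cl2, 0 °C → rt
Reagents that add atoms: none
Why: Steglich esterification acylates the only free hydroxyl under neutral conditions, so the epoxy alcohol is not exposed to base and cannot undergo Payne rearrangement.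

Step 10
Reactants: 13 methyl (2E)-2-{(S)-{(2R,3R)-3-[(1R)-1-{[(diethoxyphosphoryl)acetyl]oxy}prop-2-en-1-yl]oxiran-2-yl}[(4-methoxybenzyl)oxy]methyl}-6-methylhepta-2,6-dienoate
Product: 14 methyl (1R,2S,3E,7Z,9R,10R)-9-{[(diethoxyphosphoryl)acetyl]oxy}-2-[(4-methoxybenzyl)oxy]-7-methyl-11-oxabicyclo[8.1.0]undeca-3,7-diene-3-carboxylate
Conditions: second-generation Hoveyda–Grubbs catalyst RuCl2(H2IMes)(=CH-C6H4-2-OiPr) (10 mol%), toluene (1 mM), 80 °C
Reagents that add atoms: none
Why: Ring-closing metathesis between the vinyl group on C6 and the 1,1-disubstituted alkene should give the ten-membered ring with the ring-cis (Z) C4=C5 bond, the less strained isomer of a cyclodecene; the trans-oxirane between C6 and C9 excludes six-membered closure onto the enoate, and high dilution suppresses oligomers.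

Step 11
Reactants: 14 methyl (1R,2S,3E,7Z,9R,10R)-9-{[(diethoxyphosphoryl)acetyl]oxy}-2-[(4-methoxybenzyl)oxy]-7-methyl-11-oxabicyclo[8.1.0]undeca-3,7-diene-3-carboxylate
Product: 16 methyl (3aR,4S,5S,6E,10Z,11aR)-4-hydroxy-5-[(4-methoxybenzyl)oxy]-10-methyl-3-methylidene-2-oxo-2,3,3a,4,5,8,9,11a-octahydrocyclodeca[b]furan-6-carboxylate, via phosphono lactone 15 (not isolated)
Conditions: LiN(SiMe3)2 (1.05 equiv), THF, −78 → 45 °C; then (CH2O)n, 0 °C → rt; aq. NH4Cl
Reagents that add atoms: formaldehyde (from paraformaldehyde), C=O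
Why: Proposed new method: LiN(SiMe3)2 should deprotonate only the phosphonoacetate CH2, and the lithium-bound carbanion C11 then attacks C7 of the trans-oxirane from the side opposite the oxirane oxygen (SN2); the closest known reaction types are the telescoped intramolecular Michael addition/olefination of phosphonoacetate esters, the intermolecular opening of epoxides by phosphonoacetate anions and the Stork epoxynitrile cyclization. The γ-lactone closes by a 5-exo-tet opening, the breaking C7–O bond lying outside the new ring. C7 is set by inversion and is thus dictated by the oxirane configuration fixed in step 8, with the 6R,7R relationship placing C5 and C8 trans on the new ring; C8 keeps its oxygen with retention and emerges as the only free hydroxyl, and C11 is erased by the olefination. The 8-alkoxide is quenched at once by the acidic C11–H to give the phosphonate-stabilised lactone enolate 15, whose carbonyl cannot be attacked by the 8-oxygen and which condenses with formaldehyde (Horner–Wadsworth–Emmons) to the exocyclic methylene. The step needs 5-exo attack at C7 rather than 6-endo attack at C8 and alkylation rather than elimination; the exo trajectory open only at C7, lithium activation of the oxirane and the low basicity of the stabilised carbanion should secure both.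

Step 12
Reactants: 17 (2E)-2-methylbut-2-en-1-ol
Product: 18 [(2R,3R)-2,3-dimethyloxiran-2-yl]methanol
Conditions: Ti(OiPr)4 (5 mol%), D-(−)-diethyl tartrate (6 mol%), t-BuOOH, 4 Å molecular sieves, CH2Cl2, −20 °C
Reagents that add atoms: tert-butyl hydroperoxide, CC(C)(C)OO
Why: Sharpless asymmetric epoxidation of a primary E-allylic alcohol, in which the D-tartrate delivers oxygen to the face that gives the 2R,3R oxirane with the two methyl groups cis.

Step 13
Reactants: 18 [(2R,3R)-2,3-dimethyloxiran-2-yl]methanol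
Product: 19 (2S,3R)-2,3-dimethyloxirane-2-carboxylic acid
Conditions: RuCl3·xH2O (2 mol%), NaIO4, MeCN/EtOAc/H2O, rt
Reagents that add atoms: water, O; sodium periodate, [Na+].[O-]I(=O)(=O)=O
Why: Catalytic RuO4 oxidation takes the primary alcohol through the aldehyde hydrate to the acid without opening the oxirane; the stereocentres are untouched and only the descriptor at C2 changes.

Step 14
Reactants: 16 methyl (3aR,4S,5S,6E,10Z,11aR)-4-hydroxy-5-[(4-methoxybenzyl)oxy]-10-methyl-3-methylidene-2-oxo-2,3,3a,4,5,8,9,11a-octahydrocyclodeca[b]furan-6-carboxylate; 19 (2S,3R)-2,3-dimethyloxirane-2-carboxylic acid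
Product: 20 methyl (3aS,4S,5S,6E,10Z,11aR)-4-{[(2S,3R)-2,3-dimethyloxirane-2-carbonyl]oxy}-5-[(4-methoxybenzyl)oxy]-10-methyl-3-methylidene-2-oxo-2,3,3a,4,5,8,9,11a-octahydrocyclodeca[b]furan-6-carboxylate
Conditions: 19, 2,4,6-Cl3C6H2COCl, Et3N, THF, rt; then 16, DMAP, toluene, rt
Reagents that add atoms: none
Why: Yamaguchi esterification through the mixed anhydride acylates the single free (C8) hydroxyl with the α-quaternary epoxy acid under conditions too mild for translactonisation.

Step 15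
Reactants: 20 methyl (3aS,4S,5S,6E,10Z,11aR)-4-{[(2S,3R)-2,3-dimethyloxirane-2-carbonyl]oxy}-5-[(4-methoxybenzyl)oxy]-10-methyl-3-methylidene-2-oxo-2,3,3a,4,5,8,9,11a-octahydrocyclodeca[b]furan-6-carboxylate
Product: 21 methyl (3aS,4S,5S,6E,10Z,11aR)-4-{[(2S,3R)-2,3-dimethyloxirane-2-carbonyl]oxy}-5-hydroxy-10-methyl-3-methylidene-2-oxo-2,3,3a,4,5,8,9,11a-octahydrocyclodeca[b]furan-6-carboxylate
Conditions: DDQ, CH2Cl2/pH 7 buffer (10:1), 0 °C → rt
Reagents that add atoms: none
Why: Oxidative cleavage of the 4-methoxybenzyl ether by DDQ under buffered, neutral conditions frees the C9 hydroxyl without acyl migration and leaves the alkenes, the oxirane and the esters intact.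

Step 16
Reactants: 22 (4R)-4-benzyl-3-propanoyl-1,3-oxazolidin-2-one
Product: 23 (4R)-4-benzyl-3-[(2R,3S)-3-hydroxy-2-methylbutanoyl]-1,3-oxazolidin-2-one
Conditions: Bu2BOTf, i-Pr2NEt, CH2Cl2, −78 → 0 °C; CH3CHO, −78 → 0 °C; pH 7 buffer, MeOH, H2O2
Reagents that add atoms: acetaldehyde, CC=O
Why: Evans syn-aldol reaction in which the Z boron enolate reacts through a Zimmerman–Traxler chair and the benzyl group of the auxiliary shields one enolate face, setting both new centres (2R,3S).

Step 17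
Reactants: 23 (4R)-4-benzyl-3-[(2R,3S)-3-hydroxy-2-methylbutanoyl]-1,3-oxazolidin-2-one
Product: 24 (4R)-4-benzyl-3-{(2R,3S)-2-methyl-3-[(triethylsilyl)oxy]butanoyl}-1,3-oxazolidin-2-one
Conditions: Et3SiOTf, 2,6-lutidine, CH2Cl2, −78 → 0 °C
Reagents that add atoms: triethylsilyl trifluoromethanesulfonate, CC[Si](CC)(CC)OS(=O)(=O)C(F)(F)F
Why: Silylation of the secondary alcohol with a silyl triflate and a hindered base, which avoids retro-aldol cleavage and gives an ether removable at the end with fluoride.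

Step 18
Reactants: 24 (4R)-4-benzyl-3-{(2R,3S)-2-methyl-3-[(triethylsilyl)oxy]butanoyl}-1,3-oxazolidin-2-one
Product: 25 (2R,3S)-2-methyl-3-[(triethylsilyl)oxy]butanoic acid
Conditions: LiOH, H2O2, THF/H2O (3:1), 0 °C; Na2SO3; dilute HCl to pH 4
Reagents that add atoms: hydrogen peroxide, OO
Why: Lithium hydroperoxide attacks the exocyclic imide carbonyl selectively and sulfite reduces the peracid, so the auxiliary is removed without epimerising the α-centre.

Step 19
Reactants: 21 methyl (3aS,4S,5S,6E,10Z,11aR)-4-{[(2S,3R)-2,3-dimethyloxirane-2-carbonyl]oxy}-5-hydroxy-10-methyl-3-methylidene-2-oxo-2,3,3a,4,5,8,9,11a-octahydrocyclodeca[b]furan-6-carboxylate; 25 (2R,3S)-2-methyl-3-[(triethylsilyl)oxy]butanoic acid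
Product: 26 methyl (3aS,4S,5S,6E,10Z,11aR)-4-{[(2S,3R)-2,3-dimethyloxirane-2-carbonyl]oxy}-10-methyl-5-({(2R,3S)-2-methyl-3-[(triethylsilyl)oxy]butanoyl}oxy)-3-methylidene-2-oxo-2,3,3a,4,5,8,9,11a-octahydrocyclodeca[b]furan-6-carboxylate
Conditions: 25, 2,4,6-Cl3C6H2COCl, Et3N, toluene, rt; then 21, DMAP, rt
Reagents that add atoms: none
Why: Yamaguchi esterification of the allylic C9 hydroxyl; the hindered α-quaternary ester on O8 should not migrate under these mildly basic conditions.

Step 20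
Reactants: 26 methyl (3aS,4S,5S,6E,10Z,11aR)-4-{[(2S,3R)-2,3-dimethyloxirane-2-carbonyl]oxy}-10-methyl-5-({(2R,3S)-2-methyl-3-[(triethylsilyl)oxy]butanoyl}oxy)-3-methylidene-2-oxo-2,3,3a,4,5,8,9,11a-octahydrocyclodeca[b]furan-6-carboxylate
Product: 27 methyl (3aS,4S,5S,6E,10Z,11aR)-4-{[(2S,3R)-2,3-dimethyloxirane-2-carbonyl]oxy}-5-{[(2R,3S)-3-hydroxy-2-methylbutanoyl]oxy}-10-methyl-3-methylidene-2-oxo-2,3,3a,4,5,8,9,11a-octahydrocyclodeca[b]furan-6-carboxylate
Conditions: HF·pyridine, pyridine, THF, 0 °C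
Reagents that add atoms: none
Why: Buffered fluoride cleaves the triethylsilyl ether without opening the oxirane, adding to the methylene lactone or moving an acyl group, and gives the target.

## Compound list

1 | 4-bromo-2-methylbut-1-ene | C=C(C)CCBr | starting material
2 | 2-methylhex-1-en-5-yne | C=C(C)CCC#C | intermediate
3 | (2E)-4,4-dimethoxybut-2-enal | O=C/C=C/C(OC)OC | starting material
4 | (2E,4R)-1,1-dimethoxy-9-methyldeca-2,9-dien-5-yn-4-ol | C=C(C)CCC#C[C@H](O)/C=C/C(OC)OC | intermediate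
5 | (2E,4R)-1,1-dimethoxy-4-[(4-methoxybenzyl)oxy]-9-methyldeca-2,9-dien-5-yne | C=C(C)CCC#C[C@H](OCc1ccc(OC)cc1)/C=C/C(OC)OC | intermediate
6 | tributyl{(2E,4R,5E)-1,1-dimethoxy-4-[(4-methoxybenzyl)oxy]-9-methyldeca-2,5,9-trien-5-yl}stannane (not isolated) | C=C(C)CC/C=C(/[Sn](CCCC)(CCCC)CCCC)[C@H](OCc1ccc(OC)cc1)/C=C/C(OC)OC | intermediate
7 | (2E,4R,5E)-5-iodo-1,1-dimethoxy-4-[(4-methoxybenzyl)oxy]-9-methyldeca-2,5,9-triene | C=C(C)CC/C=C(/I)[C@H](OCc1ccc(OC)cc1)/C=C/C(OC)OC | intermediate
8 | methyl (2E)-2-{(1R,2E)-4,4-dimethoxy-1-[(4-methoxybenzyl)oxy]but-2-en-1-yl}-6-methylhepta-2,6-dienoate | C=C(C)CC/C=C(/C(=O)OC)[C@H](OCc1ccc(OC)cc1)/C=C/C(OC)OC | intermediate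
9 | methyl (2E)-2-{(1R,2E)-1-[(4-methoxybenzyl)oxy]-4-oxobut-2-en-1-yl}-6-methylhepta-2,6-dienoate | C=C(C)CC/C=C(/C(=O)OC)[C@H](OCc1ccc(OC)cc1)/C=C/C=O | intermediate
10 | methyl (2E)-2-{(1R,2E)-4-hydroxy-1-[(4-methoxybenzyl)oxy]hexa-2,5-dien-1-yl}-6-methylhepta-2,6-dienoate (both epimers at the new carbinol) | C=C(C)CC/C=C(/C(=O)OC)[C@H](OCc1ccc(OC)cc1)/C=C/C(O)C=C | intermediate
11 | methyl (2E)-2-{(S)-{(2R,3R)-3-[(1R)-1-hydroxyprop-2-en-1-yl]oxiran-2-yl}[(4-methoxybenzyl)oxy]methyl}-6-methylhepta-2,6-dienoate | C=C(C)CC/C=C(/C(=O)OC)[C@H](OCc1ccc(OC)cc1)[C@H]1O[C@@H]1[C@H](O)C=C | intermediate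
12 | (diethoxyphosphoryl)acetic acid | CCOP(=O)(OCC)CC(=O)O | starting material
13 | methyl (2E)-2-{(S)-{(2R,3R)-3-[(1R)-1-{[(diethoxyphosphoryl)acetyl]oxy}prop-2-en-1-yl]oxiran-2-yl}[(4-methoxybenzyl)oxy]methyl}-6-methylhepta-2,6-dienoate | C=C(C)CC/C=C(/C(=O)OC)[C@H](OCc1ccc(OC)cc1)[C@H]1O[C@@H]1[C@H](OC(=O)CP(=O)(OCC)OCC)C=C | intermediate
14 | methyl (1R,2S,3E,7Z,9R,10R)-9-{[(diethoxyphosphoryl)acetyl]oxy}-2-[(4-methoxybenzyl)oxy]-7-methyl-11-oxabicyclo[8.1.0]undeca-3,7-diene-3-carboxylate | CCOP(=O)(OCC)CC(=O)O[C@@H]1/C=C(/C)CC/C=C(/C(=O)OC)[C@H](OCc2ccc(OC)cc2)[C@H]3O[C@H]13 | intermediate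
15 | methyl (3aR,4S,5S,6E,10Z,11aR)-3-(diethoxyphosphoryl)-4-hydroxy-5-[(4-methoxybenzyl)oxy]-10-methyl-2-oxo-2,3,3a,4,5,8,9,11a-octahydrocyclodeca[b]furan-6-carboxylate (present as its lithium enolate; C3 not defined; not isolated) | CCOP(=O)(OCC)C1C(=O)O[C@@H]2/C=C(/C)CC/C=C(/C(=O)OC)[C@H](OCc3ccc(OC)cc3)[C@@H](O)[C@@H]12 | intermediate
16 | methyl (3aR,4S,5S,6E,10Z,11aR)-4-hydroxy-5-[(4-methoxybenzyl)oxy]-10-methyl-3-methylidene-2-oxo-2,3,3a,4,5,8,9,11a-octahydrocyclodeca[b]furan-6-carboxylate | C=C1C(=O)O[C@@H]2/C=C(/C)CC/C=C(/C(=O)OC)[C@H](OCc3ccc(OC)cc3)[C@@H](O)[C@@H]12 | intermediate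
17 | (2E)-2-methylbut-2-en-1-ol | C/C=C(\C)CO | starting material
18 | [(2R,3R)-2,3-dimethyloxiran-2-yl]methanol | OC[C@@]1(C)O[C@@H]1C | intermediate
19 | (2S,3R)-2,3-dimethyloxirane-2-carboxylic acid | OC(=O)[C@@]1(C)O[C@@H]1C | intermediate
20 | methyl (3aS,4S,5S,6E,10Z,11aR)-4-{[(2S,3R)-2,3-dimethyloxirane-2-carbonyl]oxy}-5-[(4-methoxybenzyl)oxy]-10-methyl-3-methylidene-2-oxo-2,3,3a,4,5,8,9,11a-octahydrocyclodeca[b]furan-6-carboxylate | C=C1C(=O)O[C@@H]2/C=C(/C)CC/C=C(/C(=O)OC)[C@H](OCc3ccc(OC)cc3)[C@@H](OC(=O)[C@@]4(C)O[C@@H]4C)[C@@H]12 | intermediate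
21 | methyl (3aS,4S,5S,6E,10Z,11aR)-4-{[(2S,3R)-2,3-dimethyloxirane-2-carbonyl]oxy}-5-hydroxy-10-methyl-3-methylidene-2-oxo-2,3,3a,4,5,8,9,11a-octahydrocyclodeca[b]furan-6-carboxylate | C=C1C(=O)O[C@@H]2/C=C(/C)CC/C=C(/C(=O)OC)[C@H](O)[C@@H](OC(=O)[C@@]3(C)O[C@@H]3C)[C@@H]12 | intermediate
22 | (4R)-4-benzyl-3-propanoyl-1,3-oxazolidin-2-one | CCC(=O)N1[C@H](Cc2ccccc2)COC1=O | starting material
23 | (4R)-4-benzyl-3-[(2R,3S)-3-hydroxy-2-methylbutanoyl]-1,3-oxazolidin-2-one | O=C1OC[C@@H](Cc2ccccc2)N1C(=O)[C@H](C)[C@H](C)O | intermediate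
24 | (4R)-4-benzyl-3-{(2R,3S)-2-methyl-3-[(triethylsilyl)oxy]butanoyl}-1,3-oxazolidin-2-one | O=C1OC[C@@H](Cc2ccccc2)N1C(=O)[C@H](C)[C@H](C)O[Si](CC)(CC)CC | intermediate
25 | (2R,3S)-2-methyl-3-[(triethylsilyl)oxy]butanoic acid | OC(=O)[C@H](C)[C@H](C)O[Si](CC)(CC)CC | intermediate
26 | methyl (3aS,4S,5S,6E,10Z,11aR)-4-{[(2S,3R)-2,3-dimethyloxirane-2-carbonyl]oxy}-10-methyl-5-({(2R,3S)-2-methyl-3-[(triethylsilyl)oxy]butanoyl}oxy)-3-methylidene-2-oxo-2,3,3a,4,5,8,9,11a-octahydrocyclodeca[b]furan-6-carboxylate | C=C1C(=O)O[C@@H]2/C=C(/C)CC/C=C(/C(=O)OC)[C@H](OC(=O)[C@H](C)[C@H](C)O[Si](CC)(CC)CC)[C@@H](OC(=O)[C@@]3(C)O[C@@H]3C)[C@@H]12 | intermediate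
27 | methyl (3aS,4S,5S,6E,10Z,11aR)-4-{[(2S,3R)-2,3-dimethyloxirane-2-carbonyl]oxy}-5-{[(2R,3S)-3-hydroxy-2-methylbutanoyl]oxy}-10-methyl-3-methylidene-2-oxo-2,3,3a,4,5,8,9,11a-octahydrocyclodeca[b]furan-6-carboxylate | C=C1C(=O)O[C@@H]2/C=C(/C)CC/C=C(/C(=O)OC)[C@H](OC(=O)[C@H](C)[C@H](C)O)[C@@H](OC(=O)[C@@]3(C)O[C@@H]3C)[C@@H]12 | target

## Step count and risks

Total step count: 20. Longest linear sequence: 15 steps (steps 1–11, 14, 15, 19, 20).

Steps most likely to fail:

1. Step 11 (Proposed new method). The stabilised carbanion may be too weak a nucleophile for the oxirane, or the ester may not reach the s-cis geometry needed for ring closure. The epoxide would then survive, open at C8, or be lost to slow decomposition on heating. Fallback (known chemistry, radical closure of the same C7–C11 bond): the route sets out from 11. Ring-closing metathesis under the conditions of step 10 should give the macrocyclic epoxy alcohol F1. O-Alkylation with propargyl bromide (NaH, Bu4NI, THF, 0 °C) gives the propargyl ether F2. Cp2TiCl (from Cp2TiCl2 and Zn in THF; trivalent titanium, Nugent–RajanBabu conditions) opens the oxirane homolytically, and the C7 radical closes 5-exo-dig onto the alkyne to give the methylidene-tetrahydrofuran F3 with the free 8-hydroxyl. Yamaguchi esterification with 19 gives the ester F4. Allylic oxidation of the ring CH2 next to the ring oxygen with CrO3·2C5H5N (hexavalent chromium) then gives 20, where the route is rejoined.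

2. Step 10. Closure of the strained ten-membered ring may lose out to intermolecular metathesis (oligomers), and the 1,1-disubstituted alkene may engage too slowly. Fallback (the lactone is made first and then serves as the template for ring closure): the route sets out from 13. Treatment under the conditions of step 11 should give the acyclic methylene lactone F5, in which the trans-disposed vinyl group and C8 chain sit on adjacent ring carbons. Ring-closing metathesis of F5 with the same class of ruthenium catalyst then gives 16, where the route is rejoined. The price is that six-membered closure onto the enoate is no longer excluded by the oxirane.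

3. Step 2. The zinc acetylide of an unactivated alkyl alkyne may add sluggishly, leading to incomplete conversion and eroded enantioselectivity. Fallback (asymmetric reduction instead of asymmetric C–C bond formation): the route sets out from 2 and 3. Addition of the lithium acetylide of 2 (n-BuLi, THF, −78 °C) to 3 gives the racemic alcohol F6. Oxidation with MnO2 gives the ynone F7. Corey–Bakshi–Shibata reduction (methyl oxazaborolidine antipode chosen for the 4R alcohol, BH3·SMe2, THF, −30 °C), in which the alkynyl group acts as the small substituent, then gives 4, where the route is rejoined.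

Further compounds
F1 | step 11 | methyl (1R,2S,3E,7Z,9R,10R)-9-hydroxy-2-[(4-methoxybenzyl)oxy]-7-methyl-11-oxabicyclo[8.1.0]undeca-3,7-diene-3-carboxylate | O[C@@H]1/C=C(/C)CC/C=C(/C(=O)OC)[C@H](OCc2ccc(OC)cc2)[C@H]3O[C@H]13
F2 | step 11 | methyl (1R,2S,3E,7Z,9R,10R)-2-[(4-methoxybenzyl)oxy]-7-methyl-9-(prop-2-yn-1-yloxy)-11-oxabicyclo[8.1.0]undeca-3,7-diene-3-carboxylate | C#CCO[C@@H]1/C=C(/C)CC/C=C(/C(=O)OC)[C@H](OCc2ccc(OC)cc2)[C@H]3O[C@H]13
F3 | step 11 | methyl (3aR,4S,5S,6E,10Z,11aR)-4-hydroxy-5-[(4-methoxybenzyl)oxy]-10-methyl-3-methylidene-2,3,3a,4,5,8,9,11a-octahydrocyclodeca[b]furan-6-carboxylate | C=C1CO[C@@H]2/C=C(/C)CC/C=C(/C(=O)OC)[C@H](OCc3ccc(OC)cc3)[C@@H](O)[C@@H]12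
F4 | step 11 | methyl (3aS,4S,5S,6E,10Z,11aR)-4-{[(2S,3R)-2,3-dimethyloxirane-2-carbonyl]oxy}-5-[(4-methoxybenzyl)oxy]-10-methyl-3-methylidene-2,3,3a,4,5,8,9,11a-octahydrocyclodeca[b]furan-6-carboxylate | C=C1CO[C@@H]2/C=C(/C)CC/C=C(/C(=O)OC)[C@H](OCc3ccc(OC)cc3)[C@@H](OC(=O)[C@@]4(C)O[C@@H]4C)[C@@H]12
F5 | step 10 | methyl (2E)-2-{(1S,2S)-2-[(2R,3R)-2-ethenyl-4-methylidene-5-oxooxolan-3-yl]-2-hydroxy-1-[(4-methoxybenzyl)oxy]ethyl}-6-methylhepta-2,6-dienoate | C=C(C)CC/C=C(/C(=O)OC)[C@H](OCc1ccc(OC)cc1)[C@@H](O)[C@@H]2[C@@H](C=C)OC(=O)C2=C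
F6 | step 2 | racemic (2E)-1,1-dimethoxy-9-methyldeca-2,9-dien-5-yn-4-ol | C=C(C)CCC#CC(O)/C=C/C(OC)OC
F7 | step 2 | (2E)-1,1-dimethoxy-9-methyldeca-2,9-dien-5-yn-4-one | C=C(C)CCC#CC(=O)/C=C/C(OC)OC
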